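**Plan**
- Retrosynthesis (locants of the furo[3,4-c]furan-1-one): remove five O-benzyl groups; excise ring oxygen O2 (Baeyer–Villiger retron) to reach a cis-fused 3-oxabicyclo[3.2.0]heptan-6-one; cut the cyclobutanone at C1–C6a and C3–C3a in one stroke; cut the aryl–C6 bond (Heck).
- Enabling feature: C1 (C=O) and C3 (ArCH–O) sit on the adjacent ring-fusion carbons C6a and C3a and are joined only through O2. Without O2 they are the two carbons of an aryl ketene, and C3a–C6a is the cis-alkene of a 2,5-dihydrofuran.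
- Forward: the tetrahydrofuran ring comes first (asymmetric Heck arylation of 2,3-dihydrofuran); the four-membered ring is added by a keteniminium [2+2] cycloaddition; strain-driven ring expansion gives the lactone; debenzylation ends the route.
- Stereochemistry: C6 from the ligand-controlled Heck reaction; C3a and C6a cis by suprafacial addition anti to the C6 aryl group; C3 by equilibration alpha to the cyclobutanone (exo aryl) and retention during migration.

Key step: step 5

Assumption: as for simple aryl triflates, the (R)-configured t-Bu-PHOX ligand is taken to deliver the (S)-2-aryl-2,5-dihydrofuran; should the sense prove opposite, the (S)-ligand is used.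

**Step 1**
Reactants: 1 3,4,5-tris(benzyloxy)benzoic acid
Product: 3 2-diazo-1-[3,4,5-tris(benzyloxy)phenyl]ethan-1-one, via acid chloride 2 (not isolated)
Conditions: (COCl)2, DMF (cat.), CH2Cl2, 0 °C to rt, evaporation; then Me3SiCHN2, THF–MeCN, 0 °C
Reagents that add atoms: trimethylsilyldiazomethane, C[Si](C)(C)C=[N+]=[N-]
Why: Acid chloride formation and C-acylation of the silyl diazomethane with loss of the silyl group (first stage of an Arndt–Eistert homologation) should give the alpha-diazoketone, the benzyl ethers being inert.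

**Step 2**
Reactants: 3 2-diazo-1-[3,4,5-tris(benzyloxy)phenyl]ethan-1-one
Product: 5 N,N-dimethyl-2-[3,4,5-tris(benzyloxy)phenyl]acetamide, via arylketene 4 (not isolated)
Conditions: PhCO2Ag (cat.), Et3N, Me2NH (2 M in THF), THF, −20 °C to rt, dark
Reagents that add atoms: dimethylamine, CNC
Why: Silver-catalysed Wolff rearrangement gives the arylketene, which is trapped by dimethylamine to the homologous amide (Arndt–Eistert homologation); no stereocentre is involved.

**Step 3**
Reactants: 6 3,4-bis(benzyloxy)phenol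
Product: 7 3,4-bis(benzyloxy)phenyl trifluoromethanesulfonate
Conditions: Tf2O, pyridine, CH2Cl2, 0 °C
Reagents that add atoms: trifluoromethanesulfonic anhydride, O=S(=O)(OS(=O)(=O)C(F)(F)F)C(F)(F)F
Why: Routine O-sulfonylation of a phenol gives the aryl triflate needed for the cationic Heck pathway.

**Step 4**
Reactants: 7 3,4-bis(benzyloxy)phenyl trifluoromethanesulfonate; 8 2,3-dihydrofuran
Product: 9 (2S)-2-[3,4-bis(benzyloxy)phenyl]-2,5-dihydrofuran
Conditions: Pd2(dba)3 (3 mol %), (R)-t-Bu-PHOX (7 mol %), i-Pr2NEt, 8 (excess), THF, 70 °C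
Reagents that add atoms: none
Why: Asymmetric intermolecular Heck reaction: the cationic aryl–palladium complex formed from zerovalent palladium adds across the enol ether with aryl at C2, and beta-hydride elimination away from oxygen with fast release from the P,N-ligated metal should give the 2,5-dihydrofuran without double-bond migration, the ligand choosing the enantioface and so setting C2 as S.

**Step 5**
Reactants: 5 N,N-dimethyl-2-[3,4,5-tris(benzyloxy)phenyl]acetamide; 9 (2S)-2-[3,4-bis(benzyloxy)phenyl]-2,5-dihydrofuran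
Product: 12 (1R,4S,5S,7S)-4-[3,4-bis(benzyloxy)phenyl]-7-[3,4,5-tris(benzyloxy)phenyl]-3-oxabicyclo[3.2.0]heptan-6-one, via keteniminium triflate 10 (not isolated), via cyclobutaniminium triflate 11 (not isolated)
Conditions: 5 (excess), Tf2O, 2,4,6-collidine, ClCH2CH2Cl, −20 °C; then 9, −20 to 45 °C; then H2O, rt; then DBU (cat.), CH2Cl2, rt
Reagents that add atoms: water, O
Why: Triflic anhydride and collidine turn amide 5 into the N,N-dimethylketeniminium ion 10, whose electrophilic central carbon is attacked by the C3=C4 pi bond of 9, after which the enamine carbon closes onto the developing cation; this is a keteniminium–alkene [2+2] cycloaddition of the kind well known for cyclopentene-type cis-alkenes. Only the four-membered ring is closed, in an asynchronous [2+2] mode whose second bond forms by 4-exo collapse before any bond rotation, so the ring fusion is cis. The ring-fusion stereocentres C1 and C5 are set by approach of 10 to the alkene face anti to the C2 aryl group of 9, and C7 is set under thermodynamic control, the iminium salt and then the ketone (DBU) epimerising to the exo-aryl isomer. The step needs regioselectivity, the iminium carbon bonding to C3 of 9 and the ArCH carbon to C4: the bulkier ArCH terminus should prefer the carbon flanked by the unsubstituted C5H2, and positive charge should build up on C4, remote from the more electron-withdrawing ArCH–O carbon. This regiocontrol is the least certain element of the route, and the isomeric cyclobutanone would have to be removed by chromatography.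

**Step 6**
Reactants: 12 (1R,4S,5S,7S)-4-[3,4-bis(benzyloxy)phenyl]-7-[3,4,5-tris(benzyloxy)phenyl]-3-oxabicyclo[3.2.0]heptan-6-one
Product: 13 (3S,3aR,6S,6aS)-6-[3,4-bis(benzyloxy)phenyl]-3-[3,4,5-tris(benzyloxy)phenyl]tetrahydro-1H,3H-furo[3,4-c]furan-1-one
Conditions: m-CPBA, CH2Cl2, 0 °C
Reagents that add atoms: 3-chloroperbenzoic acid, OOC(=O)c1cccc(Cl)c1
Why: Baeyer–Villiger oxidation, fast at 0 °C because ring strain is released from the Criegee adduct; the benzylic C7 should migrate with retention in preference to the ring-fusion carbon C5, which is deactivated by the beta-oxygen at C4, so oxygen enters between C6 and C7 and the aryl-bearing centre keeps its configuration.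

**Step 7**
Reactants: 13 (3S,3aR,6S,6aS)-6-[3,4-bis(benzyloxy)phenyl]-3-[3,4,5-tris(benzyloxy)phenyl]tetrahydro-1H,3H-furo[3,4-c]furan-1-one
Product: 14 (3S,3aR,6S,6aS)-6-(3,4-dihydroxyphenyl)-3-(3,4,5-trihydroxyphenyl)tetrahydro-1H,3H-furo[3,4-c]furan-1-one
Conditions: H2 (1 atm), Pd/C (10 wt %), degassed EtOAc–MeOH, rt, stopped when debenzylation is complete
Reagents that add atoms: none
Why: Hydrogenolysis of the five benzyl aryl ethers over palladium should be faster than cleavage of the two ring benzylic C–O bonds under neutral conditions, and no stereocentre is touched.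

**Compound list**
1 | 3,4,5-tris(benzyloxy)benzoic acid | OC(=O)c1cc(OCc2ccccc2)c(OCc2ccccc2)c(OCc2ccccc2)c1 | starting material
2 | 3,4,5-tris(benzyloxy)benzoyl chloride | ClC(=O)c1cc(OCc2ccccc2)c(OCc2ccccc2)c(OCc2ccccc2)c1 | intermediate
3 | 2-diazo-1-[3,4,5-tris(benzyloxy)phenyl]ethan-1-one | [N-]=[N+]=CC(=O)c1cc(OCc2ccccc2)c(OCc2ccccc2)c(OCc2ccccc2)c1 | intermediate
4 | 2-[3,4,5-tris(benzyloxy)phenyl]ethen-1-one (arylketene) | O=C=Cc1cc(OCc2ccccc2)c(OCc2ccccc2)c(OCc2ccccc2)c1 | intermediate
5 | N,N-dimethyl-2-[3,4,5-tris(benzyloxy)phenyl]acetamide | CN(C)C(=O)Cc1cc(OCc2ccccc2)c(OCc2ccccc2)c(OCc2ccccc2)c1 | intermediate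
6 | 3,4-bis(benzyloxy)phenol | Oc1ccc(OCc2ccccc2)c(OCc2ccccc2)c1 | starting material
7 | 3,4-bis(benzyloxy)phenyl trifluoromethanesulfonate | O=S(=O)(Oc1ccc(OCc2ccccc2)c(OCc2ccccc2)c1)C(F)(F)F | intermediate
8 | 2,3-dihydrofuran | C1CC=CO1 | starting material
9 | (2S)-2-[3,4-bis(benzyloxy)phenyl]-2,5-dihydrofuran | C1O[C@H](c2ccc(OCc3ccccc3)c(OCc3ccccc3)c2)C=C1 | intermediate
10 | N,N-dimethyl-2-[3,4,5-tris(benzyloxy)phenyl]ethen-1-iminium trifluoromethanesulfonate (keteniminium triflate) | C[N+](C)=C=Cc1cc(OCc2ccccc2)c(OCc2ccccc2)c(OCc2ccccc2)c1.[O-]S(=O)(=O)C(F)(F)F | intermediate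
11 | N-[(1R,4S,5R,7S)-4-[3,4-bis(benzyloxy)phenyl]-7-[3,4,5-tris(benzyloxy)phenyl]-3-oxabicyclo[3.2.0]heptan-6-ylidene]-N-methylmethanaminium trifluoromethanesulfonate | C[N+](C)=C1[C@H](c2cc(OCc3ccccc3)c(OCc3ccccc3)c(OCc3ccccc3)c2)[C@H]2CO[C@H](c3ccc(OCc4ccccc4)c(OCc4ccccc4)c3)[C@@H]12.[O-]S(=O)(=O)C(F)(F)F | intermediate
12 | (1R,4S,5S,7S)-4-[3,4-bis(benzyloxy)phenyl]-7-[3,4,5-tris(benzyloxy)phenyl]-3-oxabicyclo[3.2.0]heptan-6-one | O=C1[C@H](c2cc(OCc3ccccc3)c(OCc3ccccc3)c(OCc3ccccc3)c2)[C@H]2CO[C@H](c3ccc(OCc4ccccc4)c(OCc4ccccc4)c3)[C@@H]12 | intermediate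
13 | (3S,3aR,6S,6aS)-6-[3,4-bis(benzyloxy)phenyl]-3-[3,4,5-tris(benzyloxy)phenyl]tetrahydro-1H,3H-furo[3,4-c]furan-1-one | O=C1O[C@H](c2cc(OCc3ccccc3)c(OCc3ccccc3)c(OCc3ccccc3)c2)[C@H]2CO[C@H](c3ccc(OCc4ccccc4)c(OCc4ccccc4)c3)[C@@H]12 | intermediate
14 | (3S,3aR,6S,6aS)-6-(3,4-dihydroxyphenyl)-3-(3,4,5-trihydroxyphenyl)tetrahydro-1H,3H-furo[3,4-c]furan-1-one | O=C1O[C@H](c2cc(O)c(O)c(O)c2)[C@H]2CO[C@H](c3ccc(O)c(O)c3)[C@@H]12 | target

**Totals**
Total step count: 7. Longest linear sequence: 5 steps (steps 1, 2, 5, 6, 7 or steps 3, 4, 5, 6, 7).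

**Steps most likely to fail**

Step 5. The electron-rich bis(benzyloxy)phenyl group may assist build-up of positive charge on C3 of the dihydrofuran, or migrate to it, so that the iminium carbon bonds to C4 and the wrong regioisomer or rearranged material predominates. Acid-induced opening of the doubly activated C2–O bond of 9 is a second possible failure. The fallback sets out from 7 and comes back at 14; it makes the aryl ring electron-poor before the alkene is built. Triflate 7 is debenzylated (H2, Pd/C, EtOAc) to 3,4-dihydroxyphenyl trifluoromethanesulfonate F1 and acetylated (Ac2O, pyridine) to 4-[(trifluoromethanesulfonyl)oxy]-1,2-phenylene diacetate F2. Heck arylation of 8 as in step 4 should give 4-[(2S)-2,5-dihydrofuran-2-yl]-1,2-phenylene diacetate F3, whose aryl ring no longer donates to a cation at C3 and whose ArCH–O carbon is more strongly electron-withdrawing. Cycloaddition with keteniminium 10 (from 5) as in step 5, without DBU, should give the diacetoxy cyclobutaniminium triflate F4 and, after hydrolysis, the diacetoxy cyclobutanone F5. Baeyer–Villiger oxidation as in step 6 should give the diacetoxy lactone F6. K2CO3 (cat.) in MeOH at 0 °C under argon frees the catechol to give the catechol lactone F7, and hydrogenolysis as in step 7 gives 14.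

Step 6. The ring-fusion carbon C5 may migrate in the Criegee adduct in competition with the benzylic carbon C7, giving the isomeric lactone, or the peracid may attack the electron-rich arenes. The fallback sets out from 12 and comes back at 13; it replaces peracid oxidation by a photochemical ring expansion. Irradiation of 12 (350 nm, Pyrex, MeOH) should cleave the weaker C6–C7 bond on the benzylic side, and the acyl–benzyl biradical should close to an oxacarbene that inserts into methanol to give the methyl acetal F8. PPTS in aqueous acetone should give the lactol F9, and oxidation with n-Pr4N[RuO4] (cat.) and N-methylmorpholine N-oxide should give lactone 13.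

Step 7. Hydrogenolytic cleavage of the benzylic C3–O bond of the lactone or the C6–O bond of the ether may compete with removal of the benzyl ethers, and the free polyphenol may oxidise in air. The fallback sets out from 13 and comes back at 14; it is a non-reductive debenzylation. BCl3 and pentamethylbenzene in CH2Cl2 at −78 °C should remove the benzyl groups as cations trapped by the arene, giving 14 directly; this fallback makes no new compound (F0).

**Further compounds**
F1 | step 5 | 3,4-dihydroxyphenyl trifluoromethanesulfonate | Oc1ccc(OS(=O)(=O)C(F)(F)F)cc1O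
F2 | step 5 | 4-[(trifluoromethanesulfonyl)oxy]-1,2-phenylene diacetate | CC(=O)Oc1ccc(OS(=O)(=O)C(F)(F)F)cc1OC(C)=O
F3 | step 5 | 4-[(2S)-2,5-dihydrofuran-2-yl]-1,2-phenylene diacetate | C1O[C@H](c2ccc(OC(C)=O)c(OC(C)=O)c2)C=C1
F4 | step 5 | N-[(1R,4S,5R,7S)-4-(3,4-diacetoxyphenyl)-7-[3,4,5-tris(benzyloxy)phenyl]-3-oxabicyclo[3.2.0]heptan-6-ylidene]-N-methylmethanaminium trifluoromethanesulfonate | C[N+](C)=C1[C@H](c2cc(OCc3ccccc3)c(OCc3ccccc3)c(OCc3ccccc3)c2)[C@H]2CO[C@H](c3ccc(OC(C)=O)c(OC(C)=O)c3)[C@@H]12.[O-]S(=O)(=O)C(F)(F)F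
F5 | step 5 | (1R,4S,5S,7S)-4-(3,4-diacetoxyphenyl)-7-[3,4,5-tris(benzyloxy)phenyl]-3-oxabicyclo[3.2.0]heptan-6-one | O=C1[C@H](c2cc(OCc3ccccc3)c(OCc3ccccc3)c(OCc3ccccc3)c2)[C@H]2CO[C@H](c3ccc(OC(C)=O)c(OC(C)=O)c3)[C@@H]12
F6 | step 5 | (3S,3aR,6S,6aS)-6-(3,4-diacetoxyphenyl)-3-[3,4,5-tris(benzyloxy)phenyl]tetrahydro-1H,3H-furo[3,4-c]furan-1-one | O=C1O[C@H](c2cc(OCc3ccccc3)c(OCc3ccccc3)c(OCc3ccccc3)c2)[C@H]2CO[C@H](c3ccc(OC(C)=O)c(OC(C)=O)c3)[C@@H]12
F7 | step 5 | (3S,3aR,6S,6aS)-6-(3,4-dihydroxyphenyl)-3-[3,4,5-tris(benzyloxy)phenyl]tetrahydro-1H,3H-furo[3,4-c]furan-1-one | O=C1O[C@H](c2cc(OCc3ccccc3)c(OCc3ccccc3)c(OCc3ccccc3)c2)[C@H]2CO[C@H](c3ccc(O)c(O)c3)[C@@H]12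
F8 | step 6 | (3S,3aR,6S,6aS)-6-[3,4-bis(benzyloxy)phenyl]-1-methoxy-3-[3,4,5-tris(benzyloxy)phenyl]tetrahydro-1H,3H-furo[3,4-c]furan (both C1 epimers) | COC1O[C@H](c2cc(OCc3ccccc3)c(OCc3ccccc3)c(OCc3ccccc3)c2)[C@H]2CO[C@H](c3ccc(OCc4ccccc4)c(OCc4ccccc4)c3)[C@@H]12
F9 | step 6 | (3S,3aR,6S,6aS)-6-[3,4-bis(benzyloxy)phenyl]-3-[3,4,5-tris(benzyloxy)phenyl]tetrahydro-1H,3H-furo[3,4-c]furan-1-ol (both C1 epimers) | OC1O[C@H](c2cc(OCc3ccccc3)c(OCc3ccccc3)c(OCc3ccccc3)c2)[C@H]2CO[C@H](c3ccc(OCc4ccccc4)c(OCc4ccccc4)c3)[C@@H]12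
F0 | step 7 | none | none
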